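## The problem

The target is a depside in which ring A, a benzoic acid numbered here C1 (carboxyl), C2 (methoxy), C4 (acyloxy) and C6 (heptyl), is esterified at its C4 oxygen by ring B, a 2,4-dimethoxy-6-pentylbenzoyl group. The two rings are joined only by this aryl ester, so no ring fusion has to be built. The target has no stereocentre; the two centres that arise in a cyclohexanedione on the way control nothing and vanish on aromatisation. The real tasks are regiochemical: ring A carries three different oxygen functions (free acid at C1, methyl ether at C2, aryl ester at C4) that must be told apart, and ring B must be carboxylated next to its pentyl chain. Three points are fragile: the aryl ester falls to hydroxide or alkoxide, so the ring A carboxyl cannot be freed by saponification; the final acid, flanked by methoxy and heptyl on an electron-rich ring, may decarboxylate in hot acid; and the ester bond must be made at a carbonyl shielded by two ortho substituents. The feature that opens the route is that ring A is a 6-alkyl resorcylate: C1 with its carboxyl and the oxygenated C2 are the skeleton of a malonate, and C3 to C6 with the heptyl chain are that of (E)-undec-3-en-2-one 3. A Michael addition (C1–C6) and a Claisen condensation (C2–C3) therefore build the ring with oxygen already at C2 and C4. In the resorcylate that follows, the C2 hydroxyl is hydrogen-bonded to the ester and the C4 hydroxyl is not, which separates the two oxygens without protecting groups.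

## Retrosynthesis

Ring atoms keep the numbering above; systematic names in the steps follow lowest-locant rules, so ring A appears there as a 2-heptyl-6-methoxybenzoate.

**17 to 16.** The O–CH2Ph bond of a benzyl ester on the ring A carboxyl is cut. Only a mask that leaves by hydrogenolysis fits: a methyl ester would need saponification, which the depside ester would not survive, and a tert-butyl ester would need acid, which invites decarboxylation, and would close poorly in the Claisen step. Precursor 16 differs from 17 by one protecting group. The forward reaction only has to leave the aryl ester and the three methyl ethers alone.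

**16 to 15.** The O–CH3 bond at the C2 oxygen is cut. Methylating this oxygen last uses its low reactivity as a chelated phenol: it stays untouched while the C4 hydroxyl is acylated, whereas the reverse order would need a temporary group at C4. The forward step must alkylate a hydrogen-bonded phenol under carbonate without cleaving the depside ester.

**15 to 8 and 14.** The aryl ester C–O bond is cut. This is the most convergent cut available and gives two benzene building blocks of similar size; cutting inside ring B instead would drag the whole of ring A through a ring construction. The forward acylation must take the C4 hydroxyl of resorcylate 8, not the C2 hydroxyl, and must succeed at the hindered carbonyl of acid chloride 14.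

**14 back to 9.** Acid chloride 14 comes from acid 13, and 13 from aldehyde 12 by oxidation. The bond between C1 of ring B and its carbonyl carbon is then cut as an electrophilic formylation of dimethyl ether 10, which comes from olivetol 9 by double methylation. Olivetol 9 supplies the ring, the pentyl chain and both oxygens. The formylation must go to the position next to the pentyl chain (para to one methoxy, ortho to the other) and not between the two methoxy groups.

**8 to 6.** Aromaticity is removed: 8 is the aromatic tautomer of dehydrogenated dione 6, so the forward step is a two-electron oxidation, run as bromination to 7 and dehydrobromination. This exposes the 1,3-dicarbonyl pattern that the annulation delivers. The oxidation must stop after one equivalent and spare the benzyl ester.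

**6 to 3 and 4.** The C1–C6 and C2–C3 bonds are cut, giving (E)-undec-3-en-2-one 3 and dibenzyl malonate 4, with Michael adduct 5 on the path. This pairing is preferred over other two-bond cuts of the ring because 4 is symmetrical and commercial, 3 is one step from an aldehyde, and the ester that survives is already the benzyl ester needed at the end. Both precursors are acyclic and achiral. The forward reaction needs conjugate addition at the heptyl-bearing carbon, ring closure through the methyl ketone enolate, and no ester scrambling.

**3 to 1 and 2.** The C3=C4 double bond of the enone is cut as a Wittig reaction of octanal 1 with the stabilised ylide 2. A stabilised ylide gives the E-alkene, and the geometry is in any case lost in the next step.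

## Roads not taken

Alternative 1: The cut runs through ring B at its C1–C2 and C5–C6 bonds, so that ring B is grown on an ester already in place. In the forward direction the ring A phenol benzyl 2-heptyl-4-hydroxy-6-methoxybenzoate A1 is esterified with oct-2-ynoic acid A2 to give benzyl 2-heptyl-6-methoxy-4-(oct-2-ynoyloxy)benzoate A3. A Diels–Alder reaction of A3 with 1,1-dimethoxy-3-(trimethylsilyloxy)buta-1,3-diene A4, then loss of one acetal methoxy group and the silyl group, gives benzyl 2-heptyl-4-(4-hydroxy-2-methoxy-6-pentylbenzoyloxy)-6-methoxybenzoate A5.

- Merits: the ester bond is made with an unhindered alkynoic acid, which is easier than the acylation at a di-ortho-substituted benzoyl carbon in the chosen plan. The polarity of diene and ynoate fixes the ring B substitution pattern.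
- Weak points: A3 is an internal, β-alkyl alkyne with a single activating group, a slow dienophile that would need heat. A4 is a moisture-sensitive ketene acetal that may also attack the aryl ester carbonyl. A5 still carries a free C4 hydroxyl on ring B that must be methylated, so the oxygen differentiation the cycloaddition offers is wasted here. A1 must be made first, which means the ring A synthesis of the chosen plan plus a protect, methylate, deprotect sequence.
- Comparison: this road is better at the esterification. The chosen plan sets against that nucleophilic catalysis and an electron-rich acyl group that ionises readily, and it takes ring B in three steps from olivetol 9 with both methyl ethers in place.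

Alternative 2: The cut removes the heptyl group from C6 and the carboxyl carbon from C1 of ring A, with the depside ester already present. In the forward direction 4-iodo-3-methoxyphenyl 2,4-dimethoxy-6-pentylbenzoate A6, 1-iodoheptane A7 and tert-butyl acrylate A8 are joined in a Catellani reaction catalysed by Pd(OAc)2 with norbornene A9 as mediator. Ortho-alkylation at C6 is followed by ipso Heck termination at C1, giving tert-butyl (E)-3-[4-(2,4-dimethoxy-6-pentylbenzoyloxy)-2-heptyl-6-methoxyphenyl]acrylate A10. No ring is formed.

- Merits: three components meet in one step, the side chain enters late from a simple alkyl iodide, and no ring has to be constructed. For making chain analogues this road is better than the chosen plan.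
- Weak points: the carboxyl carbon arrives two carbons too long, so the alkene of A10 must be cleaved oxidatively and the resulting aldehyde oxidised, in the presence of two electron-rich arenes that are themselves open to oxidants. The tert-butyl ester of A8 is discarded. The aryl ester must survive carbonate base in a hot polar solvent.
- Comparison: more convergent, but the chosen plan delivers the carboxyl carbon at the right oxidation level from the malonate and needs no oxidative cleavage.

Alternative 3: The cut takes the depside C–O bond and the C1–C6 bond of ring B together. In the forward direction thermolysis of 2,2-dimethyl-6-(2,4-dioxononyl)-4H-1,3-dioxin-4-one A11 releases the acylketene dodec-1-ene-1,3,5,7-tetrone A12. Phenol A1 traps it as benzyl 2-heptyl-6-methoxy-4-[(3,5,7-trioxododecanoyl)oxy]benzoate A13, and aldol closure of C2 onto the C7 ketone with dehydration gives benzyl 4-(2,4-dihydroxy-6-pentylbenzoyloxy)-2-heptyl-6-methoxybenzoate A14.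

- Merits: the ester bond is formed by addition to a ketene rather than by substitution at a hindered carbonyl, which removes the hardest bond formation of the chosen plan. Ring B appears in the same flask.
- Weak points: a phenol is a weaker ketene trap than an aliphatic alcohol. A13 is an activated aryl ester whose C5 enol oxygen can lactonise to a pyranone and expel A1. A14 has two free phenols on ring B, one of them chelated, so three phenol methylations are needed overall instead of one. A11 takes several steps to prepare, and A1 is still required.
- Comparison: superior for the ester bond itself, but longer; the chosen plan takes ring B ready-made from olivetol 9 and spends its key step on ring A, which no commercial arene supplies.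

Key step: step 2

## Route

Remark: the target is achiral; dione 6 is written as its racemic trans diketo tautomer although it will exist largely as enols, and 7 is written as the 3-bromo compound without defined configuration.

Step 1
Reactants: 1 octanal; 2 1-(triphenylphosphoranylidene)propan-2-one
Product: 3 (E)-undec-3-en-2-one
Conditions: toluene, 80 °C
Reagents that add atoms: none
Why: Wittig olefination with a stabilised keto ylide, which should give the E-enone; the geometry is not carried further.

Step 2
Reactants: 3 (E)-undec-3-en-2-one; 4 dibenzyl malonate
Product: 6 benzyl trans-6-heptyl-2,4-dioxocyclohexane-1-carboxylate (racemic; 1S,6R enantiomer drawn), via Michael adduct 5 (not isolated)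
Conditions: NaH (1.1 equiv), BnOH (1.5 equiv), THF, 0 °C to reflux; then 1 M HCl, 0 °C
Reagents that add atoms: none
Why: Sodium benzyloxide deprotonates 4, and the malonate anion adds in a Michael sense to C4 of 3, the heptyl-bearing β-carbon, giving adduct 5 and the C1–C6 bond of ring A. Proton exchange then makes the methyl ketone enolate available; its carbon attacks one benzyl ester carbonyl in an intramolecular Claisen (Dieckmann-type) condensation that forms the C2–C3 bond and expels benzyloxide. The closure is 6-(enolendo)-exo-trig, a favoured mode, whereas the internal enolate could only close a four-membered ring and returns by proton transfer. Deprotonation of the product to its β-diketone enolate makes the sequence irreversible and pulls the reversible Michael step forward. The closest known reaction is the malonate–alk-3-en-2-one annulation to 6-alkyl-2,4-dioxocyclohexanecarboxylates with methoxide in methanol; only the ester alkyl group differs here. The new stereocentres C1 and C6 form without external control; C1 epimerises through the enol, so the trans isomer with ester and heptyl both equatorial should prevail, and both centres are erased in step 3. Regioselectivity rests on polarity alone, and matching benzyloxide to benzyl esters keeps transesterification degenerate.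

Step 3
Reactants: 6 benzyl trans-6-heptyl-2,4-dioxocyclohexane-1-carboxylate
Product: 8 benzyl 2-heptyl-4,6-dihydroxybenzoate, via bromodione 7 (not isolated)
Conditions: Br2 (1.0 equiv), DMF, 0 °C; then 70 °C
Reagents that add atoms: none
Why: Halogenative aromatisation of a dihydroresorcylate: the enol of the 1,3-dione is brominated at the carbon between the two ketones, and formal loss of HBr through the enol tautomers on warming, followed by tautomerisation, gives the resorcylate. One equivalent of bromine added cold limits ring bromination.

Step 4
Reactants: 9 olivetol (5-pentylbenzene-1,3-diol)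
Product: 10 1,3-dimethoxy-5-pentylbenzene
Conditions: MeI, K2CO3, acetone, reflux
Reagents that add atoms: iodomethane, CI
Why: Williamson ether synthesis on both unhindered phenols.

Step 5
Reactants: 10 1,3-dimethoxy-5-pentylbenzene
Product: 12 2,4-dimethoxy-6-pentylbenzaldehyde, via aryl iminium salt 11 (not isolated)
Conditions: POCl3, DMF, 0 °C to 60 °C; then H2O, 0 °C
Reagents that add atoms: N,N-dimethylformamide, CN(C)C=O; water, O
Why: Vilsmeier–Haack formylation. Attack para to one methoxy and ortho to the other is the usual outcome for 5-alkylresorcinol dimethyl ethers, because the position between the two methoxy groups is the more crowded.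

Step 6
Reactants: 12 2,4-dimethoxy-6-pentylbenzaldehyde
Product: 13 2,4-dimethoxy-6-pentylbenzoic acid
Conditions: NaClO2, NaH2PO4, 2-methyl-2-butene, t-BuOH/H2O, rt
Reagents that add atoms: sodium chlorite, [Na+].[O-]Cl=O
Why: Pinnick oxidation; excess alkene scavenger takes up hypochlorous acid and protects the electron-rich ring from chlorination.

Step 7
Reactants: 13 2,4-dimethoxy-6-pentylbenzoic acid
Product: 14 2,4-dimethoxy-6-pentylbenzoyl chloride
Conditions: (COCl)2, DMF (cat.), CH2Cl2, 0 °C to rt; evaporated and used crude
Reagents that add atoms: oxalyl chloride, O=C(Cl)C(=O)Cl
Why: Acid chloride formation through the catalytic chloroiminium species; neutral conditions leave the methyl ethers intact.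

Step 8
Reactants: 8 benzyl 2-heptyl-4,6-dihydroxybenzoate; 14 2,4-dimethoxy-6-pentylbenzoyl chloride
Product: 15 benzyl 4-[(2,4-dimethoxy-6-pentylbenzoyl)oxy]-2-heptyl-6-hydroxybenzoate
Conditions: Et3N, DMAP (0.2 equiv), CH2Cl2, 0 °C to rt
Reagents that add atoms: none
Why: DMAP-catalysed O-acylation of a phenol by an acid chloride. The hydroxyl para to the ester is the more acidic and is unhindered, while the ortho hydroxyl is tied up in a hydrogen bond to the ester carbonyl, so one equivalent of 14 should acylate the para oxygen only.

Step 9
Reactants: 15 benzyl 4-[(2,4-dimethoxy-6-pentylbenzoyl)oxy]-2-heptyl-6-hydroxybenzoate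
Product: 16 benzyl 4-[(2,4-dimethoxy-6-pentylbenzoyl)oxy]-2-heptyl-6-methoxybenzoate
Conditions: MeI, K2CO3, DMF, rt to 40 °C
Reagents that add atoms: iodomethane, CI
Why: Williamson methylation of the chelated phenol in a dipolar aprotic solvent; the depside ester is shielded by its two ortho substituents and should withstand anhydrous carbonate.

Step 10
Reactants: 16 benzyl 4-[(2,4-dimethoxy-6-pentylbenzoyl)oxy]-2-heptyl-6-methoxybenzoate
Product: 17 4-[(2,4-dimethoxy-6-pentylbenzoyl)oxy]-2-heptyl-6-methoxybenzoic acid (CNP0206304.0)
Conditions: H2 (1 atm), 10% Pd/C, EtOAc, rt
Reagents that add atoms: none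
Why: Hydrogenolysis of the benzyl ester under neutral conditions at room temperature; aryl esters and aryl methyl ethers are inert, and the acid is never exposed to heat or strong acid.

## Compound list

1 | octanal | CCCCCCCC=O | starting material
2 | 1-(triphenylphosphoranylidene)propan-2-one | CC(=O)C=P(c1ccccc1)(c1ccccc1)c1ccccc1 | starting material
3 | (E)-undec-3-en-2-one | CCCCCCC/C=C/C(C)=O | intermediate
4 | dibenzyl malonate | O=C(CC(=O)OCc1ccccc1)OCc1ccccc1 | starting material
5 | dibenzyl 2-(2-oxoundecan-4-yl)propanedioate (racemic; not isolated) | CCCCCCCC(CC(C)=O)C(C(=O)OCc1ccccc1)C(=O)OCc1ccccc1 | intermediate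
6 | benzyl trans-6-heptyl-2,4-dioxocyclohexane-1-carboxylate (racemic; 1S,6R enantiomer drawn) | CCCCCCC[C@@H]1CC(=O)CC(=O)[C@H]1C(=O)OCc1ccccc1 | intermediate
7 | benzyl 3-bromo-6-heptyl-2,4-dioxocyclohexane-1-carboxylate (mixture of stereoisomers; not isolated) | CCCCCCCC1CC(=O)C(Br)C(=O)C1C(=O)OCc1ccccc1 | intermediate
8 | benzyl 2-heptyl-4,6-dihydroxybenzoate | CCCCCCCc1cc(O)cc(O)c1C(=O)OCc1ccccc1 | intermediate
9 | olivetol (5-pentylbenzene-1,3-diol) | CCCCCc1cc(O)cc(O)c1 | starting material
10 | 1,3-dimethoxy-5-pentylbenzene | CCCCCc1cc(OC)cc(OC)c1 | intermediate
11 | N-[(2,4-dimethoxy-6-pentylphenyl)methylidene]-N-methylmethanaminium chloride (not isolated) | CCCCCc1cc(OC)cc(OC)c1C=[N+](C)C.[Cl-] | intermediate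
12 | 2,4-dimethoxy-6-pentylbenzaldehyde | CCCCCc1cc(OC)cc(OC)c1C=O | intermediate
13 | 2,4-dimethoxy-6-pentylbenzoic acid | CCCCCc1cc(OC)cc(OC)c1C(=O)O | intermediate
14 | 2,4-dimethoxy-6-pentylbenzoyl chloride | CCCCCc1cc(OC)cc(OC)c1C(=O)Cl | intermediate
15 | benzyl 4-[(2,4-dimethoxy-6-pentylbenzoyl)oxy]-2-heptyl-6-hydroxybenzoate | CCCCCCCc1cc(OC(=O)c2c(CCCCC)cc(OC)cc2OC)cc(O)c1C(=O)OCc1ccccc1 | intermediate
16 | benzyl 4-[(2,4-dimethoxy-6-pentylbenzoyl)oxy]-2-heptyl-6-methoxybenzoate | CCCCCCCc1cc(OC(=O)c2c(CCCCC)cc(OC)cc2OC)cc(OC)c1C(=O)OCc1ccccc1 | intermediate
17 | 4-[(2,4-dimethoxy-6-pentylbenzoyl)oxy]-2-heptyl-6-methoxybenzoic acid | CCCCCCCc1cc(OC(=O)c2c(CCCCC)cc(OC)cc2OC)cc(OC)c1C(=O)O | target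

## Step count and risks

Total step count: 10. Longest linear sequence: 7 steps (steps 4 to 10, from olivetol 9 through 10, 12, 13, 14, 15 and 16 to 17). The ring A branch (steps 1 to 3) joins at step 8.

**Step 2 (key step).** The most likely failure is stalling after the conjugate addition. The methyl ketone enolate needed for ring closure is the least populated anion of adduct 5, so retro-Michael reaction and base-induced self-condensation of enone 3 can compete, and any moisture would saponify benzyl esters. The fallback changes the pairing of the two halves and sets out from octanal 1. Wittig reaction with benzyl (triphenylphosphoranylidene)acetate gives benzyl (E)-dec-2-enoate F1, an acceptor that cannot self-condense through a ketone enolate. Michael addition of benzyl acetoacetate to it, mediated by sodium benzyloxide, gives dibenzyl 2-acetyl-3-heptylpentanedioate F2. The acetyl methyl enolate of this adduct closes onto the distal ester, forming C3–C4 in place of C2–C3, and the sequence comes back to the route at dione 6.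

**Step 3.** Bromide and HBr in warm DMF may dealkylate the benzyl ester, after which the β-keto acid or resorcylic acid would decarboxylate; excess bromine would also brominate the electron-rich ring. The fallback sets out from 6 and replaces halogenation–elimination by dehydrogenation with Hg(OAc)2 and NaOAc in refluxing AcOH. Divalent mercury acts as a two-electron oxidant through α-mercuration of the dione and loss of zerovalent mercury, with no halide present. It comes back to the route at 8 and makes no new compound.

**Step 8.** Acyl transfer from the di-ortho-substituted acid chloride 14 may be slow, so that hydrolysis competes, or forcing conditions may erode the preference for the para hydroxyl and lead to double acylation. The fallback sets out from acid 13 and resorcylate 8. Trifluoroacetic anhydride in toluene at room temperature converts 13 into 2,4-dimethoxy-6-pentylbenzoic trifluoroacetic anhydride F3, which ionises to the stabilised acylium ion; the non-chelated hydroxyl of 8 captures it. This is the classical depside esterification, and it comes back to the route at 15.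

**Step 9.** Under carbonate the phenoxide of 15 may attack the depside ester of a second molecule, causing acyl transfer or cleavage, while the hydrogen-bonded phenol is alkylated only slowly. The fallback reorders the functionalisation of ring A and sets out from 8. Allyl bromide and K2CO3 in acetone alkylate the non-chelated hydroxyl, giving benzyl 2-heptyl-6-hydroxy-4-(prop-2-en-1-yloxy)benzoate F4. MeI and K2CO3 in DMF at 50 °C, with no depside ester present, then give benzyl 2-heptyl-6-methoxy-4-(prop-2-en-1-yloxy)benzoate F5. The zerovalent palladium complex Pd(PPh3)4 with morpholine in THF removes the allyl group, giving benzyl 2-heptyl-4-hydroxy-6-methoxybenzoate F6. Acylation of F6 with 14 under the conditions of step 8 comes back to the route at 16.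

## Further compounds

F1 | step 2 | benzyl (E)-dec-2-enoate | CCCCCCC/C=C/C(=O)OCc1ccccc1
F2 | step 2 | dibenzyl 2-acetyl-3-heptylpentanedioate | CCCCCCCC(CC(=O)OCc1ccccc1)C(C(C)=O)C(=O)OCc1ccccc1
F0 | step 3 | none | none
F3 | step 8 | 2,4-dimethoxy-6-pentylbenzoic trifluoroacetic anhydride | CCCCCc1cc(OC)cc(OC)c1C(=O)OC(=O)C(F)(F)F
F4 | step 9 | benzyl 2-heptyl-6-hydroxy-4-(prop-2-en-1-yloxy)benzoate | CCCCCCCc1cc(OCC=C)cc(O)c1C(=O)OCc1ccccc1
F5 | step 9 | benzyl 2-heptyl-6-methoxy-4-(prop-2-en-1-yloxy)benzoate | CCCCCCCc1cc(OCC=C)cc(OC)c1C(=O)OCc1ccccc1
F6 | step 9 | benzyl 2-heptyl-4-hydroxy-6-methoxybenzoate | CCCCCCCc1cc(O)cc(OC)c1C(=O)OCc1ccccc1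
A1 | alternative 1 | benzyl 2-heptyl-4-hydroxy-6-methoxybenzoate | CCCCCCCc1cc(O)cc(OC)c1C(=O)OCc1ccccc1
A2 | alternative 1 | oct-2-ynoic acid | CCCCCC#CC(=O)O
A3 | alternative 1 | benzyl 2-heptyl-6-methoxy-4-(oct-2-ynoyloxy)benzoate | CCCCCC#CC(=O)Oc1cc(CCCCCCC)c(C(=O)OCc2ccccc2)c(OC)c1
A4 | alternative 1 | 1,1-dimethoxy-3-(trimethylsilyloxy)buta-1,3-diene | COC(OC)=CC(=C)O[Si](C)(C)C
A5 | alternative 1 | benzyl 2-heptyl-4-(4-hydroxy-2-methoxy-6-pentylbenzoyloxy)-6-methoxybenzoate | CCCCCCCc1cc(OC(=O)c2c(CCCCC)cc(O)cc2OC)cc(OC)c1C(=O)OCc1ccccc1
A6 | alternative 2 | 4-iodo-3-methoxyphenyl 2,4-dimethoxy-6-pentylbenzoate | CCCCCc1cc(OC)cc(OC)c1C(=O)Oc1ccc(I)c(OC)c1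
A7 | alternative 2 | 1-iodoheptane | CCCCCCCI
A8 | alternative 2 | tert-butyl acrylate | C=CC(=O)OC(C)(C)C
A9 | alternative 2 | norbornene (bicyclo[2.2.1]hept-2-ene) | C1=CC2CCC1C2
A10 | alternative 2 | tert-butyl (E)-3-[4-(2,4-dimethoxy-6-pentylbenzoyloxy)-2-heptyl-6-methoxyphenyl]acrylate | CCCCCCCc1cc(OC(=O)c2c(CCCCC)cc(OC)cc2OC)cc(OC)c1/C=C/C(=O)OC(C)(C)C
A11 | alternative 3 | 2,2-dimethyl-6-(2,4-dioxononyl)-4H-1,3-dioxin-4-one | CCCCCC(=O)CC(=O)CC1=CC(=O)OC(C)(C)O1
A12 | alternative 3 | dodec-1-ene-1,3,5,7-tetrone (acylketene) | CCCCCC(=O)CC(=O)CC(=O)C=C=O
A13 | alternative 3 | benzyl 2-heptyl-6-methoxy-4-[(3,5,7-trioxododecanoyl)oxy]benzoate | CCCCCC(=O)CC(=O)CC(=O)CC(=O)Oc1cc(CCCCCCC)c(C(=O)OCc2ccccc2)c(OC)c1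
A14 | alternative 3 | benzyl 4-(2,4-dihydroxy-6-pentylbenzoyloxy)-2-heptyl-6-methoxybenzoate | CCCCCCCc1cc(OC(=O)c2c(CCCCC)cc(O)cc2O)cc(OC)c1C(=O)OCc1ccccc1
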